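**Plan** (labdane numbering: ring A = C1–C5/C10, ring B = C5–C10, C17 = CH2 on C8, C19 = CH2OAc on C4, C20 = CH3 on C10)
Retrosynthesis: cut C12–C13 (side chain off as an enol triflate), then the C4–CH3 bond, then in one operation the two ring bonds C9–C10 and C4–C5, then C1–C2 and C11–C12 of an open homogeranyl chain.
Forward: geranyl bromide → homogeranyl chain → β-keto ester (C19 ester, temporary C3 ketone) → Mn(III)/Cu(II) radical cascade in which ring A closes first and ring B closes last (C10 radical onto C9), the C8 radical ending as the C8=C17 methylene → C4 methylation → removal of the C3 oxygen and the auxiliary → Negishi union with the C13–C16 unit → acid release.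
Enabling feature: C5=C10 and C8=C9 are the two E-trisubstituted alkenes of a 1,5-diene, each with its methyl (C20, C17) on the inner carbon, so both closures are 6-endo and C17 can give up H to form the exocyclic alkene; the C19 carbonyl plus a C3 ketone make C4 the radical site.
Stereochemistry: absolute sense from a (−)-8-phenylmenthyl ester, C5/C9/C10 from the chair–chair transition state of the E,E-diene, C4 from methylation anti to C20, 13Z from stereoretentive coupling of an (E)-enol triflate.

Key step: step 7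

Assumption: the sense of induction of 8-phenylmenthyl acetoacetates in this cyclisation is taken as (+)-auxiliary → 10β-methyl (normal) series, hence the (−)-(1R,2S,5R)-auxiliary for this 10α-methyl (ent) target; if the sense is opposite, the (+)-auxiliary is used and nothing else changes.

Step 1
Reactants: 1 geranyl bromide
Product: 3 homogeraniol, via homogeranyl(isopropoxy)dimethylsilane 2 (not isolated)
Conditions: iPrOMe2SiCH2MgCl, CuI (5 mol%), THF, 0 °C; then 30% H2O2, KF, KHCO3, THF/MeOH, rt
Reagents that add atoms: (isopropoxydimethylsilyl)methylmagnesium chloride (CC(C)O[Si](C)(C)C[Mg]Cl); hydrogen peroxide (OO)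
Why: Copper-catalysed SN2 coupling of the primary allylic bromide with a hydroxymethyl Grignard equivalent, then Fleming–Tamao oxidation of the C–Si bond, should add the C12 carbinol carbon and leave the E-alkene untouched.

Step 2
Reactants: 3 homogeraniol
Product: 4 homogeranyl tert-butyldiphenylsilyl ether
Conditions: TBDPSCl, imidazole, DMF, rt
Reagents that add atoms: tert-butyl(chloro)diphenylsilane (CC(C)(C)[Si](Cl)(c1ccccc1)c1ccccc1)
Why: Standard silylation; the TBDPS ether is chosen because it should survive acetic acid, LiAlH4 and tin hydride in steps 7–11.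

Step 3
Reactants: 4 homogeranyl tert-butyldiphenylsilyl ether
Product: 5 (2E,6E)-10-(tert-butyldiphenylsilyloxy)-2,6-dimethyldeca-2,6-dien-1-ol
Conditions: SeO2 (0.3 equiv), t-BuOOH, salicylic acid (cat.), CH2Cl2, 0 °C → rt
Reagents that add atoms: tert-butyl hydroperoxide (CC(C)(C)OO)
Why: Riley-type allylic oxidation (ene reaction then [2,3]-shift) is selective for the E-methyl of the terminal trisubstituted alkene and should give the E-allylic alcohol that becomes C1.

Step 4
Reactants: 5 (2E,6E)-10-(tert-butyldiphenylsilyloxy)-2,6-dimethyldeca-2,6-dien-1-ol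
Product: 6 (2E,6E)-1-bromo-10-(tert-butyldiphenylsilyloxy)-2,6-dimethyldeca-2,6-diene
Conditions: CBr4, PPh3, CH2Cl2, −20 → 0 °C
Reagents that add atoms: carbon tetrabromide (BrC(Br)(Br)Br)
Why: Appel reaction under neutral conditions should convert the primary allylic alcohol to the bromide without allylic transposition or E/Z scrambling.

Step 5
Reactants: 7 (−)-(1R,2S,5R)-8-phenylmenthol
Product: 8 (1R,2S,5R)-8-phenylmenthyl acetoacetate
Conditions: tert-butyl acetoacetate, toluene, 110 °C, tert-butanol distilled off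
Reagents that add atoms: tert-butyl acetoacetate (CC(=O)CC(=O)OC(C)(C)C)
Why: Thermal transacetoacetylation via acetylketene should acylate the hindered secondary alcohol without touching its stereocentres.

Step 6
Reactants: 8 (1R,2S,5R)-8-phenylmenthyl acetoacetate; 6 (2E,6E)-1-bromo-10-(tert-butyldiphenylsilyloxy)-2,6-dimethyldeca-2,6-diene
Product: 9 (1R,2S,5R)-8-phenylmenthyl (6E,10E)-13-(tert-butyldiphenylsilyloxy)-6,10-dimethyl-3-oxotrideca-6,10-dienoate
Conditions: LDA (2.2 equiv), THF, 0 °C; then 6, 0 °C; aq NH4Cl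
Reagents that add atoms: none
Why: γ-Alkylation of the acetoacetate dianion by the allylic bromide (SN2) should form the C1–C2 bond and complete the open-chain precursor with both E-alkenes in place.

Step 7
Reactants: 9 (1R,2S,5R)-8-phenylmenthyl (6E,10E)-13-(tert-butyldiphenylsilyloxy)-6,10-dimethyl-3-oxotrideca-6,10-dienoate
Product: 11 (1R,2S,5R)-8-phenylmenthyl 12-(tert-butyldiphenylsilyloxy)-3-oxo-13,14,15,16,18-pentanor-ent-labd-8(17)-en-19-oate, via monocyclic C10 radical 10 (not isolated)
Conditions: Mn(OAc)3·2H2O (2.2 equiv), Cu(OAc)2·H2O (1 equiv, regenerated), degassed AcOH, 25 °C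
Reagents that add atoms: none
Why: The Mn(III) enolate of the β-keto ester is oxidised to the electrophilic C4 radical, which adds to C5 of the E-C5=C10 alkene (ring A), the tertiary C10 radical 10 then adds to C9 of the E-C8=C9 alkene to close ring B last, and Cu(II) oxidises the tertiary C8 radical with loss of a C17 hydrogen to the 8(17)-methylene. The reaction type is the Mn(OAc)3/Cu(OAc)2 oxidative free-radical polyene cyclisation of unsaturated β-keto esters, including its 8-phenylmenthyl ester variant. Both closures are 6-endo-trig because the methyl on the inner alkene carbon (C10, then C8) blocks the 5-exo mode. C5, C10 and C9 are set by a chair–chair transition state of the two E-alkenes (H5 anti to the C20 methyl, C9 chain equatorial and cis to C20), and the absolute sense by the phenyl ring of the auxiliary shielding one face of the dicarbonyl radical; C4 remains epimerisable and is fixed in step 8. The step needs facial selectivity (auxiliary; the minor diastereomer should be separable because the auxiliary is still attached), Hofmann-type elimination to the exocyclic alkene (Cu(II) takes hydrogen from the least hindered methyl) and no over-oxidation of the enolisable product (limited Mn(III), room temperature).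

Step 8
Reactants: 11 (1R,2S,5R)-8-phenylmenthyl 12-(tert-butyldiphenylsilyloxy)-3-oxo-13,14,15,16,18-pentanor-ent-labd-8(17)-en-19-oate
Product: 12 (1R,2S,5R)-8-phenylmenthyl 12-(tert-butyldiphenylsilyloxy)-3-oxo-13,14,15,16-tetranor-ent-labd-8(17)-en-19-oate
Conditions: K2CO3, MeI, acetone, 40 °C
Reagents that add atoms: iodomethane (CI)
Why: C-Alkylation of the cyclic β-keto ester enolate should occur on the face anti to the axial C20 methyl, so the new methyl ends equatorial and the ester axial (C19, cis to C20), creating the C4 quaternary centre.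

Step 9
Reactants: 12 (1R,2S,5R)-8-phenylmenthyl 12-(tert-butyldiphenylsilyloxy)-3-oxo-13,14,15,16-tetranor-ent-labd-8(17)-en-19-oate
Product: 13 12-(tert-butyldiphenylsilyloxy)-13,14,15,16-tetranor-ent-labd-8(17)-ene-3,19-diol (3-OH equatorial)
Conditions: LiAlH4, THF, 0 °C → reflux; Fieser work-up
Reagents that add atoms: none
Why: Hydride reduction should convert the hindered ester to the C19 carbinol, releasing the auxiliary for recovery, and the C3 ketone mainly to the equatorial alcohol, the epimer that can bridge to C19 in step 10.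

Step 10
Reactants: 13 12-(tert-butyldiphenylsilyloxy)-13,14,15,16-tetranor-ent-labd-8(17)-ene-3,19-diol
Product: 14 3,19-cyclic thionocarbonate of diol 13
Conditions: 1,1'-thiocarbonyldiimidazole, DMAP (cat.), toluene, 90 °C
Reagents that add atoms: 1,1'-thiocarbonyldiimidazole (S=C(n1ccnc1)n1ccnc1)
Why: Thiocarbonylation of a 1,3-diol whose equatorial C3–O and axial C19–O bonds are gauche should close the six-membered cyclic thionocarbonate.

Step 11
Reactants: 14 3,19-cyclic thionocarbonate of diol 13
Product: 16 tetranor diol (13,14,15,16-tetranor-ent-labd-8(17)-ene-12,19-diol), via S-stannyl thiocarbonate 15 (not isolated)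
Conditions: Bu3SnH, AIBN (cat.), toluene, 110 °C; then TBAF, THF, rt
Reagents that add atoms: none
Why: Barton-type radical deoxygenation of a cyclic thionocarbonate should fragment toward the more stable secondary C3 radical, which is reduced to CH2, after which fluoride cleaves the stannyl thiocarbonate on C19–O and the silyl ether on C12–O in the same flask.

Step 12
Reactants: 16 tetranor diol (13,14,15,16-tetranor-ent-labd-8(17)-ene-12,19-diol)
Product: 17 12-iodo-13,14,15,16-tetranor-ent-labd-8(17)-en-19-ol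
Conditions: I2 (1.05 equiv), PPh3, imidazole, CH2Cl2, 0 °C
Reagents that add atoms: iodine (II)
Why: Appel-type iodination should select the unhindered C12 primary alcohol over the axial neopentyl C19 alcohol on steric grounds.

Step 13
Reactants: 17 12-iodo-13,14,15,16-tetranor-ent-labd-8(17)-en-19-ol
Product: 18 12-iodo-13,14,15,16-tetranor-ent-labd-8(17)-en-19-yl acetate
Conditions: Ac2O, Et3N, DMAP (cat.), CH2Cl2, 0 °C → rt
Reagents that add atoms: acetic anhydride (CC(=O)OC(C)=O)
Why: DMAP-catalysed acetylation should install the final C19 acetate on the hindered primary alcohol; the alkyl iodide is inert under these conditions.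

Step 14
Reactants: 19 tert-butyl 4-chloro-3-oxobutanoate
Product: 20 tert-butyl 4-acetoxy-3-oxobutanoate
Conditions: KOAc, AcOH, DMF, rt
Reagents that add atoms: potassium acetate (CC(=O)[O-].[K+])
Why: SN2 displacement of the activated α-chloroketone chloride by acetate should deliver the C16 acetate on the C13–C16 unit.

Step 15
Reactants: 20 tert-butyl 4-acetoxy-3-oxobutanoate
Product: 21 tert-butyl (E)-4-acetoxy-3-(trifluoromethylsulfonyloxy)but-2-enoate
Conditions: Tf2O, aq Me4NOH, hexanes/toluene, 5 °C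
Reagents that add atoms: trifluoromethanesulfonic anhydride (O=S(=O)(OS(=O)(=O)C(F)(F)F)C(F)(F)F)
Why: O-Triflation of the β-keto ester enolate with a non-chelating counter-ion should favour the extended enolate and hence the (E)-enol triflate, with OTf trans to the ester and CH2OAc cis to it.

Step 16
Reactants: 18 12-iodo-13,14,15,16-tetranor-ent-labd-8(17)-en-19-yl acetate; 21 tert-butyl (E)-4-acetoxy-3-(trifluoromethylsulfonyloxy)but-2-enoate
Product: 23 tert-butyl (13Z)-16,19-diacetoxy-ent-labda-8(17),13-dien-15-oate, via alkylzinc iodide 22 (not isolated)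
Conditions: Zn dust (TMSCl/BrCH2CH2Br-activated), LiCl, THF, 40 °C; then 21, Pd(PPh3)4 (5 mol%), THF, 45 °C
Reagents that add atoms: none
Why: Zinc insertion into the primary iodide tolerates the acetate, and Negishi coupling with the enol triflate proceeds with retention at the sp2 carbon, so C12 replaces OTf trans to the ester and the 13Z geometry (C16 cis to C15) follows from 21.

Step 17
Reactants: 23 tert-butyl (13Z)-16,19-diacetoxy-ent-labda-8(17),13-dien-15-oate
Product: 25 (13Z)-16,19-diacetoxy-ent-labda-8(17),13-dien-15-oic acid (CNP0181814.1), via trimethylsilyl ester 24 (not isolated)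
Conditions: TMSOTf, 2,6-lutidine, CH2Cl2, 0 °C; then pH 4 aqueous buffer
Reagents that add atoms: none
Why: Silyl triflate-mediated cleavage of the tert-butyl ester (loss of isobutene, then hydrolysis of the silyl ester) under lutidine buffering should free the acid without touching the two acetates, the exocyclic alkene or the Z-enoate.

**Compound list**
1 | geranyl bromide, (2E)-1-bromo-3,7-dimethylocta-2,6-diene | CC(C)=CCC/C(C)=C/CBr | starting material
2 | homogeranyl(isopropoxy)dimethylsilane, (3E)-configured | CC(C)=CCC/C(C)=C/CC[Si](C)(C)OC(C)C | intermediate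
3 | homogeraniol, (3E)-4,8-dimethylnona-3,7-dien-1-ol | CC(C)=CCC/C(C)=C/CCO | intermediate
4 | homogeranyl tert-butyldiphenylsilyl ether | CC(C)=CCC/C(C)=C/CCO[Si](c1ccccc1)(c1ccccc1)C(C)(C)C | intermediate
5 | (2E,6E)-10-(tert-butyldiphenylsilyloxy)-2,6-dimethyldeca-2,6-dien-1-ol | OC/C(C)=C/CC/C(C)=C/CCO[Si](c1ccccc1)(c1ccccc1)C(C)(C)C | intermediate
6 | (2E,6E)-1-bromo-10-(tert-butyldiphenylsilyloxy)-2,6-dimethyldeca-2,6-diene | BrC/C(C)=C/CC/C(C)=C/CCO[Si](c1ccccc1)(c1ccccc1)C(C)(C)C | intermediate
7 | (−)-(1R,2S,5R)-8-phenylmenthol | C[C@@H]1CC[C@H]([C@@H](C1)O)C(C)(C)c1ccccc1 | starting material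
8 | (1R,2S,5R)-8-phenylmenthyl acetoacetate | CC(=O)CC(=O)O[C@@H]1C[C@H](C)CC[C@H]1C(C)(C)c1ccccc1 | intermediate
9 | (1R,2S,5R)-8-phenylmenthyl (6E,10E)-13-(tert-butyldiphenylsilyloxy)-6,10-dimethyl-3-oxotrideca-6,10-dienoate | O=C(CC(=O)CC/C(C)=C/CC/C(C)=C/CCO[Si](c1ccccc1)(c1ccccc1)C(C)(C)C)O[C@@H]1C[C@H](C)CC[C@H]1C(C)(C)c1ccccc1 | intermediate
10 | monocyclic C10 radical: ring A closed (C3 ketone, C4 ester, C5–H), tertiary radical at C10, E-C8=C9 alkene still open | O=C1CC[C](C)[C@H](CC/C(C)=C/CCO[Si](c2ccccc2)(c2ccccc2)C(C)(C)C)[C@H]1C(=O)O[C@@H]1C[C@H](C)CC[C@H]1C(C)(C)c1ccccc1 | intermediate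
11 | (1R,2S,5R)-8-phenylmenthyl 12-(tert-butyldiphenylsilyloxy)-3-oxo-13,14,15,16,18-pentanor-ent-labd-8(17)-en-19-oate (trans-decalin, 5β-H, 9β-H, 10α-CH3; C4–H epimerisable, drawn with equatorial ester) | C=C1CC[C@@H]2[C@@H](C(=O)O[C@@H]3C[C@H](C)CC[C@H]3C(C)(C)c3ccccc3)C(=O)CC[C@@]2(C)[C@@H]1CCO[Si](c1ccccc1)(c1ccccc1)C(C)(C)C | intermediate
12 | (1R,2S,5R)-8-phenylmenthyl 12-(tert-butyldiphenylsilyloxy)-3-oxo-13,14,15,16-tetranor-ent-labd-8(17)-en-19-oate (C4: CH3 equatorial, ester axial and cis to C20) | C=C1CC[C@@H]2[C@](C)(C(=O)O[C@@H]3C[C@H](C)CC[C@H]3C(C)(C)c3ccccc3)C(=O)CC[C@@]2(C)[C@@H]1CCO[Si](c1ccccc1)(c1ccccc1)C(C)(C)C | intermediate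
13 | 12-(tert-butyldiphenylsilyloxy)-13,14,15,16-tetranor-ent-labd-8(17)-ene-3,19-diol (3-OH equatorial) | C=C1CC[C@@H]2[C@](C)(CO)[C@H](O)CC[C@@]2(C)[C@@H]1CCO[Si](c1ccccc1)(c1ccccc1)C(C)(C)C | intermediate
14 | 3,19-cyclic thionocarbonate of 13 | C=C1CC[C@@H]2[C@]3(C)COC(=S)O[C@@H]3CC[C@@]2(C)[C@@H]1CCO[Si](c1ccccc1)(c1ccccc1)C(C)(C)C | intermediate
15 | S-(tributylstannyl) O-[12-(tert-butyldiphenylsilyloxy)-13,14,15,16-tetranor-ent-labd-8(17)-en-19-yl] thiocarbonate | C=C1CC[C@@H]2[C@](C)(COC(=O)S[Sn](CCCC)(CCCC)CCCC)CCC[C@@]2(C)[C@@H]1CCO[Si](c1ccccc1)(c1ccccc1)C(C)(C)C | intermediate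
16 | 13,14,15,16-tetranor-ent-labd-8(17)-ene-12,19-diol | C=C1CC[C@@H]2[C@](C)(CO)CCC[C@@]2(C)[C@@H]1CCO | intermediate
17 | 12-iodo-13,14,15,16-tetranor-ent-labd-8(17)-en-19-ol | C=C1CC[C@@H]2[C@](C)(CO)CCC[C@@]2(C)[C@@H]1CCI | intermediate
18 | 12-iodo-13,14,15,16-tetranor-ent-labd-8(17)-en-19-yl acetate | C=C1CC[C@@H]2[C@](C)(COC(C)=O)CCC[C@@]2(C)[C@@H]1CCI | intermediate
19 | tert-butyl 4-chloro-3-oxobutanoate | ClCC(=O)CC(=O)OC(C)(C)C | starting material
20 | tert-butyl 4-acetoxy-3-oxobutanoate | CC(=O)OCC(=O)CC(=O)OC(C)(C)C | intermediate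
21 | tert-butyl (E)-4-acetoxy-3-(trifluoromethylsulfonyloxy)but-2-enoate | CC(=O)OC/C(OS(=O)(=O)C(F)(F)F)=C\C(=O)OC(C)(C)C | intermediate
22 | (19-acetoxy-13,14,15,16-tetranor-ent-labd-8(17)-en-12-yl)zinc iodide | C=C1CC[C@@H]2[C@](C)(COC(C)=O)CCC[C@@]2(C)[C@@H]1CC[Zn]I | intermediate
23 | tert-butyl (13Z)-16,19-diacetoxy-ent-labda-8(17),13-dien-15-oate | C=C1CC[C@@H]2[C@](C)(COC(C)=O)CCC[C@@]2(C)[C@@H]1CC/C(=C/C(=O)OC(C)(C)C)COC(C)=O | intermediate
24 | trimethylsilyl (13Z)-16,19-diacetoxy-ent-labda-8(17),13-dien-15-oate | C=C1CC[C@@H]2[C@](C)(COC(C)=O)CCC[C@@]2(C)[C@@H]1CC/C(=C/C(=O)O[Si](C)(C)C)COC(C)=O | intermediate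
25 | (13Z)-16,19-diacetoxy-ent-labda-8(17),13-dien-15-oic acid (CNP0181814.1) | C=C1CC[C@@H]2[C@](C)(COC(C)=O)CCC[C@@]2(C)[C@@H]1CC/C(=C/C(=O)O)COC(C)=O | target

**Step count and risks**
Total step count: 17 (including the auxiliary branch, step 5, and the enol triflate branch, steps 14–15).
Longest linear sequence: 14 steps (1–4, 6–13, 16, 17) from geranyl bromide.

Three steps most likely to fail:

Step 7. The auxiliary may discriminate the two faces of the C4 radical too weakly in the first C–C bond formation, or the diastereomers may not separate; loss of a C7 hydrogen instead of a C17 hydrogen in the copper oxidation would also erode the exocyclic alkene. The fallback drops auxiliary control and resolves later. It sets out from bromide 6, which is alkylated with the dianion of methyl acetoacetate to give the methyl β-keto ester F1. The same Mn(III)/Cu(II) cascade gives the racemic bicyclic methyl keto ester F2, K2CO3/MeI gives the racemic C4-methylated keto ester F3, and LiAlH4 gives racemic 13. Esterification of the primary C19 hydroxyl with (R)-2-methoxy-2-phenylacetic acid (DCC, DMAP) gives two diastereomeric esters. The one of the required series, the 19-O-[(R)-methoxyphenylacetyl] ester F4, is separated by chromatography and cleaved with K2CO3/MeOH. The fallback comes back to the route at 13.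

Step 16. The triflation in step 15 may give the wrong or a mixed alkene geometry, and the sp3–sp2 coupling may suffer protodezincation or β-hydride elimination. The fallback replaces cross-coupling by a syn-carbocupration, which fixes the geometry mechanistically. It sets out from iodo alcohol 17, which is silylated (TBSCl, imidazole) to the 19-O-TBS iodide F5. tert-Butyldimethyl(prop-2-ynyloxy)silane is converted with n-BuLi and Boc2O into the ynoate tert-butyl 4-(tert-butyldimethylsilyloxy)but-2-ynoate F6. Iodine–lithium exchange on F5 (t-BuLi, −78 °C), transmetalation with CuBr·SMe2 and syn addition to F6 at −78 °C, then protonation, give the bis-silyl (13Z)-enoate F7, with C12 cis to H and C16 cis to the ester. HF·pyridine gives the dihydroxy tert-butyl ester F8, which is acetylated at once (Ac2O, DMAP) to avoid lactonisation. The fallback comes back to the route at 23.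

Step 11. The thionocarbonate radical may fragment toward the primary C19–O bond, or chain propagation may stall at the hindered ring. The fallback is a stepwise deoxygenation at the keto ester stage. It sets out from 12, which NaBH4 reduces to the 3-hydroxy ester F9. Phenyl chlorothionoformate/DMAP gives the 3-O-phenoxythiocarbonyl ester F10, and Bu3SnH/AIBN (Barton–McCombie deoxygenation) gives the 3-deoxy ester F11. LiAlH4 gives the 12-silyloxy 19-alcohol F12, and TBAF removes the silyl group. The fallback comes back to the route at 16.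

**Further compounds**
F1 | step 7 | methyl (6E,10E)-13-(tert-butyldiphenylsilyloxy)-6,10-dimethyl-3-oxotrideca-6,10-dienoate | COC(=O)CC(=O)CC/C(C)=C/CC/C(C)=C/CCO[Si](c1ccccc1)(c1ccccc1)C(C)(C)C
F2 | step 7 | racemic methyl 12-(tert-butyldiphenylsilyloxy)-3-oxo-13,14,15,16,18-pentanorlabd-8(17)-en-19-oate (ent enantiomer drawn) | C=C1CC[C@@H]2[C@@H](C(=O)OC)C(=O)CC[C@@]2(C)[C@@H]1CCO[Si](c1ccccc1)(c1ccccc1)C(C)(C)C
F3 | step 7 | racemic methyl 12-(tert-butyldiphenylsilyloxy)-3-oxo-13,14,15,16-tetranorlabd-8(17)-en-19-oate (ent enantiomer drawn) | C=C1CC[C@@H]2[C@](C)(C(=O)OC)C(=O)CC[C@@]2(C)[C@@H]1CCO[Si](c1ccccc1)(c1ccccc1)C(C)(C)C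
F4 | step 7 | 19-O-[(R)-2-methoxy-2-phenylacetyl] ester of diol 13 | C=C1CC[C@@H]2[C@](C)(COC(=O)[C@H](OC)c3ccccc3)[C@H](O)CC[C@@]2(C)[C@@H]1CCO[Si](c1ccccc1)(c1ccccc1)C(C)(C)C
F5 | step 16 | 19-O-tert-butyldimethylsilyl ether of iodide 17 | C=C1CC[C@@H]2[C@](C)(CO[Si](C)(C)C(C)(C)C)CCC[C@@]2(C)[C@@H]1CCI
F6 | step 16 | tert-butyl 4-(tert-butyldimethylsilyloxy)but-2-ynoate | CC(C)(C)OC(=O)C#CCO[Si](C)(C)C(C)(C)C
F7 | step 16 | tert-butyl (13Z)-16,19-bis(tert-butyldimethylsilyloxy)-ent-labda-8(17),13-dien-15-oate | C=C1CC[C@@H]2[C@](C)(CO[Si](C)(C)C(C)(C)C)CCC[C@@]2(C)[C@@H]1CC/C(=C/C(=O)OC(C)(C)C)CO[Si](C)(C)C(C)(C)C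
F8 | step 16 | tert-butyl (13Z)-16,19-dihydroxy-ent-labda-8(17),13-dien-15-oate | C=C1CC[C@@H]2[C@](C)(CO)CCC[C@@]2(C)[C@@H]1CC/C(=C/C(=O)OC(C)(C)C)CO
F9 | step 11 | (1R,2S,5R)-8-phenylmenthyl 12-(tert-butyldiphenylsilyloxy)-3-hydroxy-13,14,15,16-tetranor-ent-labd-8(17)-en-19-oate (3-OH equatorial) | C=C1CC[C@@H]2[C@](C)(C(=O)O[C@@H]3C[C@H](C)CC[C@H]3C(C)(C)c3ccccc3)[C@H](O)CC[C@@]2(C)[C@@H]1CCO[Si](c1ccccc1)(c1ccccc1)C(C)(C)C
F10 | step 11 | 3-O-(phenoxythiocarbonyl) derivative of F9 | C=C1CC[C@@H]2[C@](C)(C(=O)O[C@@H]3C[C@H](C)CC[C@H]3C(C)(C)c3ccccc3)[C@H](OC(=S)Oc3ccccc3)CC[C@@]2(C)[C@@H]1CCO[Si](c1ccccc1)(c1ccccc1)C(C)(C)C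
F11 | step 11 | (1R,2S,5R)-8-phenylmenthyl 12-(tert-butyldiphenylsilyloxy)-13,14,15,16-tetranor-ent-labd-8(17)-en-19-oate | C=C1CC[C@@H]2[C@](C)(C(=O)O[C@@H]3C[C@H](C)CC[C@H]3C(C)(C)c3ccccc3)CCC[C@@]2(C)[C@@H]1CCO[Si](c1ccccc1)(c1ccccc1)C(C)(C)C
F12 | step 11 | 12-(tert-butyldiphenylsilyloxy)-13,14,15,16-tetranor-ent-labd-8(17)-en-19-ol | C=C1CC[C@@H]2[C@](C)(CO)CCC[C@@]2(C)[C@@H]1CCO[Si](c1ccccc1)(c1ccccc1)C(C)(C)C
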